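## Retrosynthetic overview

1. Target 17 comes from the (2S)-5,7-bis(methoxymethyl) flavanone 15 by acetal cleavage in the last step.
2. Ring C is the only ring made and is closed last, at the C2–O1 bond, by a catalyst-controlled oxa-Michael cyclization of 2'-hydroxychalcone 14, which sets C2. Rings A and B are bought as phloroglucinol and 3,4-dimethoxycinnamic acid.
3. Chalcone 14 comes from aryllithium 11 and cinnamoyl Weinreb amide 10. The oxygen that becomes O1 carries a 1-ethoxyethyl acetal and the two oxygens flanking the geranyl chain carry MOM, so the 6-geranyl (not 8-geranyl) pattern is fixed by construction.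
4. Geranyl arene 7 comes from 3,5-bis(methoxymethoxy)phenol 3 (from phloroglucinol 1) by dianion formation, SN2 alkylation with geranyl bromide 4 (E-alkene kept) and O-capping.

Assumption: catalyst-bound ion pairs of step 5 are not numbered; catalyst BIMP-1 is 1-[3,5-bis(trifluoromethyl)phenyl]-3-(3,3-dimethyl-1-{[tris(4-methoxyphenyl)-λ5-phosphanylidene]amino}butan-2-yl)thiourea, SMILES (configuration not encoded) COc1ccc(cc1)P(=NCC(NC(=S)Nc1cc(cc(c1)C(F)(F)F)C(F)(F)F)C(C)(C)C)(c1ccc(OC)cc1)c1ccc(OC)cc1, pre-made from tert-leucinol by the usual azide/Staudinger sequence and not counted as a step; the acetal carbon of the 1-ethoxyethyl group is racemic and is removed before C2 is set.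

## Route

Step 1
Reactants: 1 phloroglucinol (benzene-1,3,5-triol)
Product: 3 3,5-bis(methoxymethoxy)phenol, via 5-(methoxymethoxy)benzene-1,3-diol 2 (not isolated)
Conditions: MOMCl (2.0 equiv), K2CO3 (2.5 equiv), acetone, 0 °C → rt
Reagents that add atoms: chloromethyl methyl ether, COCCl
Why: Williamson-type O-alkylation of the phenol with the α-chloro ether (MOM protection), where two equivalents make the bis-ether the main statistical product (about 40 %, mono- and tris-ethers separated and recycled) and no stereocenter is formed.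

Step 2
Reactants: 3 3,5-bis(methoxymethoxy)phenol; 4 geranyl bromide [(2E)-1-bromo-3,7-dimethylocta-2,6-diene]
Product: 7 5-(1-ethoxyethoxy)-2-[(2E)-3,7-dimethylocta-2,6-dien-1-yl]-1,3-bis(methoxymethoxy)benzene, via lithium 4-lithio-3,5-bis(methoxymethoxy)phenolate 5 (not isolated), via lithium 4-geranyl-3,5-bis(methoxymethoxy)phenolate 6 (not isolated)
Conditions: n-BuLi (2.3 equiv), THF, 0 °C → rt; then 4 (1.05 equiv), −78 → 0 °C; then CH3CHCl(OEt) (1.5 equiv), 0 °C → rt
Reagents that add atoms: 1-chloroethyl ethyl ether, CCOC(C)Cl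
Why: Directed ortho metalation, in which the lithium phenolate deactivates its own ortho positions so the second equivalent of base removes the proton flanked by both OMOM groups, is followed by SN2 alkylation of the aryllithium at the primary allylic bromide (E-alkene untouched) and O-alkylation of the remaining phenolate by the α-chloro ether, the only new stereocenter being the racemic, temporary acetal carbon.

Step 3
Reactants: 8 (2E)-3-(3,4-dimethoxyphenyl)prop-2-enoic acid (3,4-dimethoxycinnamic acid)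
Product: 10 (2E)-3-(3,4-dimethoxyphenyl)-N-methoxy-N-methylprop-2-enamide, via 3,4-dimethoxycinnamoyl imidazolide 9 (not isolated)
Conditions: CDI (1.1 equiv), CH2Cl2, rt; then MeNHOMe·HCl (1.2 equiv), rt
Reagents that add atoms: N,O-dimethylhydroxylamine hydrochloride, CNOC.Cl
Why: Standard amide coupling through the acyl imidazolide gives the Weinreb amide without touching the E-alkene, and no stereocenter is formed.

Step 4
Reactants: 7 5-(1-ethoxyethoxy)-2-[(2E)-3,7-dimethylocta-2,6-dien-1-yl]-1,3-bis(methoxymethoxy)benzene; 10 (2E)-3-(3,4-dimethoxyphenyl)-N-methoxy-N-methylprop-2-enamide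
Product: 14 (2E)-3-(3,4-dimethoxyphenyl)-1-{3-[(2E)-3,7-dimethylocta-2,6-dien-1-yl]-6-hydroxy-2,4-bis(methoxymethoxy)phenyl}prop-2-en-1-one, via aryllithium 11 (not isolated), via tetrahedral lithium aminoalkoxide 12 (not isolated), via 1-ethoxyethyl-protected chalcone 13 (not isolated)
Conditions: n-BuLi (1.2 equiv), THF, −20 → 0 °C; then 10 (1.1 equiv), −78 → 0 °C; then 0.5 M aq HCl/THF, 0 °C → rt, 30 min
Reagents that add atoms: none
Why: Directed ortho metalation at the only ring C–H left (two positions equivalent by symmetry, each between the 1-ethoxyethoxy and an OMOM group) followed by Weinreb ketone synthesis, whose chelated adduct prevents over-addition, gives the E-enone, and the dilute acid releases the ketone and hydrolyses the acetaldehyde-derived acetal far faster than the formaldehyde-derived MOM ethers, so only the oxygen remote from the geranyl chain is freed.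

Step 5
Reactants: 14 (2E)-3-(3,4-dimethoxyphenyl)-1-{3-[(2E)-3,7-dimethylocta-2,6-dien-1-yl]-6-hydroxy-2,4-bis(methoxymethoxy)phenyl}prop-2-en-1-one
Product: 15 (2S)-2-(3,4-dimethoxyphenyl)-6-[(2E)-3,7-dimethylocta-2,6-dien-1-yl]-5,7-bis(methoxymethoxy)-2,3-dihydro-4H-chromen-4-one
Conditions: BIMP-1 (10 mol %, used as whichever enantiomer delivers the 2S flavanone), toluene, 4 Å MS, −20 °C, 48 h; AcOH (20 mol %) quench at −20 °C, silica plug
Reagents that add atoms: none
Why: Proposed new method: a catalytic enantioselective 6-endo oxa-Michael cyclization of an unactivated 2'-hydroxychalcone by a bifunctional iminophosphorane–thiourea superbase, in which the iminophosphorane deprotonates the chelated ortho hydroxyl to a tight aminophosphonium phenolate ion pair, the thiourea takes over the carbonyl oxygen and stabilizes the developing enolate, the tert-butyl group of the chosen enantiomer's backbone is proposed to shield the Re face so that the phenolate oxygen adds to the Si face of C-β (aryl > C-α > H) and forms the C2–O1 bond with 2S configuration, and C-protonation of the enolate by the aminophosphonium turns the catalyst over, while the product has no acidic O–H and a much less acidic C3–H so retro-Michael racemization should be slow at −20 °C and the buttressed ortho OMOM group twists the chalcone and favours the closed form; the closest known reaction types are the iminophosphorane-catalyzed intramolecular oxa-Michael addition of alcohols to enoates and enamides and the thiourea-catalyzed cyclization of α-carboxy-activated 2'-hydroxychalcones, and the observed sense settles the choice between the mirror-image catalysts from D- and L-tert-leucinol.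

Step 6
Reactants: 15 (2S)-2-(3,4-dimethoxyphenyl)-6-[(2E)-3,7-dimethylocta-2,6-dien-1-yl]-5,7-bis(methoxymethoxy)-2,3-dihydro-4H-chromen-4-one
Product: 17 (2S)-2-(3,4-dimethoxyphenyl)-6-[(2E)-3,7-dimethylocta-2,6-dien-1-yl]-5,7-dihydroxy-2,3-dihydro-4H-chromen-4-one, via 5-hydroxy-7-methoxymethoxy flavanone 16 (not isolated)
Conditions: 3 M HCl, MeOH, rt → 40 °C, 2–4 h
Reagents that add atoms: none
Why: Acid-catalyzed acetal methanolysis (MOM cleavage, the ortho-carbonyl ether first) under conditions expected to leave the trisubstituted alkenes uncyclized and the flavanone ring closed, so the E-geranyl chain and the 2S center set in step 5 are retained.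

## Compound list

1 | phloroglucinol (benzene-1,3,5-triol) | Oc1cc(O)cc(O)c1 | starting material
2 | 5-(methoxymethoxy)benzene-1,3-diol | COCOc1cc(O)cc(O)c1 | intermediate
3 | 3,5-bis(methoxymethoxy)phenol | COCOc1cc(O)cc(OCOC)c1 | intermediate
4 | geranyl bromide, (2E)-1-bromo-3,7-dimethylocta-2,6-diene | BrC/C=C(\C)CCC=C(C)C | starting material
5 | lithium 4-lithio-3,5-bis(methoxymethoxy)phenolate | [Li]Oc1cc(OCOC)c([Li])c(OCOC)c1 | intermediate
6 | lithium 4-[(2E)-3,7-dimethylocta-2,6-dien-1-yl]-3,5-bis(methoxymethoxy)phenolate | [Li]Oc1cc(OCOC)c(C/C=C(\C)CCC=C(C)C)c(OCOC)c1 | intermediate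
7 | 5-(1-ethoxyethoxy)-2-[(2E)-3,7-dimethylocta-2,6-dien-1-yl]-1,3-bis(methoxymethoxy)benzene (racemic at the acetal carbon) | CCOC(C)Oc1cc(OCOC)c(C/C=C(\C)CCC=C(C)C)c(OCOC)c1 | intermediate
8 | (2E)-3-(3,4-dimethoxyphenyl)prop-2-enoic acid | COc1ccc(/C=C/C(=O)O)cc1OC | starting material
9 | (2E)-3-(3,4-dimethoxyphenyl)-1-(1H-imidazol-1-yl)prop-2-en-1-one | COc1ccc(/C=C/C(=O)n2ccnc2)cc1OC | intermediate
10 | (2E)-3-(3,4-dimethoxyphenyl)-N-methoxy-N-methylprop-2-enamide | COc1ccc(/C=C/C(=O)N(C)OC)cc1OC | intermediate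
11 | {6-(1-ethoxyethoxy)-3-[(2E)-3,7-dimethylocta-2,6-dien-1-yl]-2,4-bis(methoxymethoxy)phenyl}lithium | CCOC(C)Oc1cc(OCOC)c(C/C=C(\C)CCC=C(C)C)c(OCOC)c1[Li] | intermediate
12 | lithium (2E)-3-(3,4-dimethoxyphenyl)-1-{6-(1-ethoxyethoxy)-3-[(2E)-3,7-dimethylocta-2,6-dien-1-yl]-2,4-bis(methoxymethoxy)phenyl}-1-[methoxy(methyl)amino]prop-2-en-1-olate (stereoisomer mixture) | CCOC(C)Oc1cc(OCOC)c(C/C=C(\C)CCC=C(C)C)c(OCOC)c1C(O[Li])(N(C)OC)/C=C/c1ccc(OC)c(OC)c1 | intermediate
13 | (2E)-3-(3,4-dimethoxyphenyl)-1-{6-(1-ethoxyethoxy)-3-[(2E)-3,7-dimethylocta-2,6-dien-1-yl]-2,4-bis(methoxymethoxy)phenyl}prop-2-en-1-one (racemic at the acetal carbon) | CCOC(C)Oc1cc(OCOC)c(C/C=C(\C)CCC=C(C)C)c(OCOC)c1C(=O)/C=C/c1ccc(OC)c(OC)c1 | intermediate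
14 | (2E)-3-(3,4-dimethoxyphenyl)-1-{3-[(2E)-3,7-dimethylocta-2,6-dien-1-yl]-6-hydroxy-2,4-bis(methoxymethoxy)phenyl}prop-2-en-1-one | Oc1cc(OCOC)c(C/C=C(\C)CCC=C(C)C)c(OCOC)c1C(=O)/C=C/c1ccc(OC)c(OC)c1 | intermediate
15 | (2S)-2-(3,4-dimethoxyphenyl)-6-[(2E)-3,7-dimethylocta-2,6-dien-1-yl]-5,7-bis(methoxymethoxy)-2,3-dihydro-4H-chromen-4-one | COc1ccc([C@@H]2CC(=O)c3c(cc(OCOC)c(C/C=C(\C)CCC=C(C)C)c3OCOC)O2)cc1OC | intermediate
16 | (2S)-2-(3,4-dimethoxyphenyl)-6-[(2E)-3,7-dimethylocta-2,6-dien-1-yl]-5-hydroxy-7-(methoxymethoxy)-2,3-dihydro-4H-chromen-4-one | COc1ccc([C@@H]2CC(=O)c3c(cc(OCOC)c(C/C=C(\C)CCC=C(C)C)c3O)O2)cc1OC | intermediate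
17 | (2S)-2-(3,4-dimethoxyphenyl)-6-[(2E)-3,7-dimethylocta-2,6-dien-1-yl]-5,7-dihydroxy-2,3-dihydro-4H-chromen-4-one | COc1ccc([C@@H]2CC(=O)c3c(cc(O)c(C/C=C(\C)CCC=C(C)C)c3O)O2)cc1OC | target

## Step count and risk

Total step count: 6 (steps 1–6).
Longest linear sequence: 5 steps (1 → 3 → 7 → 14 → 15 → 17, steps 1, 2, 4, 5, 6); step 3 is a one-step side branch.

The three steps most likely to fail are steps 5, 2 and 4.

Step 5 (the proposed new cyclization) may give low enantiomeric excess, incomplete conversion or slow product racemization. The fallback uses known chemistry and sets out from 14. The classical racemic oxa-Michael closure (NaOAc, EtOH, reflux) gives the racemic flavanone F7. Preparative chromatography on a chiral stationary phase (amylose tris(3,5-dimethylphenylcarbamate)) then separates the enantiomers and delivers 15, where the route resumes. The unwanted (2R)-enantiomer F8 is re-equilibrated with NaOAc in hot EtOH through ring opening to 14 and recycled.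

Step 2 may fail if the second deprotonation of the phenolate is slow or unselective, or if the phenolate oxygen competes for geranyl bromide. The fallback sets out from 3 and replaces the dianion by a blocking-group strategy. Compound 3 is silylated (TIPSCl, imidazole, DMF) to [3,5-bis(methoxymethoxy)phenoxy]tri(propan-2-yl)silane F1. The bulky silyl ether shields both of its ortho positions, so n-BuLi (THF, 0 °C) gives only the 4-lithio derivative F2. This is alkylated with 4 to the geranylated silyl ether F3. TBAF (THF, 0 °C) frees 4-[(2E)-3,7-dimethylocta-2,6-dien-1-yl]-3,5-bis(methoxymethoxy)phenol F4. Ethyl vinyl ether with catalytic pyridinium p-toluenesulfonate (CH2Cl2, rt) then gives 7, where the route resumes.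

Step 4 may fail if the hindered aryllithium adds sluggishly or in the conjugate sense to the unsaturated Weinreb amide. The fallback sets out from 7, which is lithiated to 11 as before. Instead of the amide, 11 is added at −78 °C to purchased (2E)-3-(3,4-dimethoxyphenyl)prop-2-enal F5, a far more electrophilic carbonyl that reacts 1,2. After NH4Cl work-up this gives the allylic alcohol (2E)-3-(3,4-dimethoxyphenyl)-1-{6-(1-ethoxyethoxy)-3-[(2E)-3,7-dimethylocta-2,6-dien-1-yl]-2,4-bis(methoxymethoxy)phenyl}prop-2-en-1-ol F6. MnO2 (CH2Cl2, rt) oxidizes this allylic, benzylic alcohol to 13, where the fallback comes back to the route. Compound 13 is isolated here and hydrolysed with 0.5 M aq HCl/THF to 14 as in step 4.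

## Further compounds

F1 | step 2 | [3,5-bis(methoxymethoxy)phenoxy]tri(propan-2-yl)silane | CC(C)[Si](C(C)C)(C(C)C)Oc1cc(OCOC)cc(OCOC)c1
F2 | step 2 | [4-lithio-3,5-bis(methoxymethoxy)phenoxy]tri(propan-2-yl)silane | CC(C)[Si](C(C)C)(C(C)C)Oc1cc(OCOC)c([Li])c(OCOC)c1
F3 | step 2 | {4-[(2E)-3,7-dimethylocta-2,6-dien-1-yl]-3,5-bis(methoxymethoxy)phenoxy}tri(propan-2-yl)silane | CC(C)[Si](C(C)C)(C(C)C)Oc1cc(OCOC)c(C/C=C(\C)CCC=C(C)C)c(OCOC)c1
F4 | step 2 | 4-[(2E)-3,7-dimethylocta-2,6-dien-1-yl]-3,5-bis(methoxymethoxy)phenol | Oc1cc(OCOC)c(C/C=C(\C)CCC=C(C)C)c(OCOC)c1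
F5 | step 4 | (2E)-3-(3,4-dimethoxyphenyl)prop-2-enal (purchased) | COc1ccc(/C=C/C=O)cc1OC
F6 | step 4 | (2E)-3-(3,4-dimethoxyphenyl)-1-{6-(1-ethoxyethoxy)-3-[(2E)-3,7-dimethylocta-2,6-dien-1-yl]-2,4-bis(methoxymethoxy)phenyl}prop-2-en-1-ol (stereoisomer mixture) | CCOC(C)Oc1cc(OCOC)c(C/C=C(\C)CCC=C(C)C)c(OCOC)c1C(O)/C=C/c1ccc(OC)c(OC)c1
F7 | step 5 | racemic 2-(3,4-dimethoxyphenyl)-6-[(2E)-3,7-dimethylocta-2,6-dien-1-yl]-5,7-bis(methoxymethoxy)-2,3-dihydro-4H-chromen-4-one | COc1ccc(C2CC(=O)c3c(cc(OCOC)c(C/C=C(\C)CCC=C(C)C)c3OCOC)O2)cc1OC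
F8 | step 5 | (2R)-2-(3,4-dimethoxyphenyl)-6-[(2E)-3,7-dimethylocta-2,6-dien-1-yl]-5,7-bis(methoxymethoxy)-2,3-dihydro-4H-chromen-4-one | COc1ccc([C@H]2CC(=O)c3c(cc(OCOC)c(C/C=C(\C)CCC=C(C)C)c3OCOC)O2)cc1OC
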